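The cyclopentane of the target is a folded linalool. Its methyl carbinol carbon C-2′ is linalool C-3. The bond between the two ring methines, C-1′ (bearing the CH2–aryl arm) and C-5′ (bearing isopropenyl), corresponds to a linalool C-2/C-6 connection, and this bond is the disconnection. The precursor is an open-chain (R)-β-hydroxy ester carrying an (E)-allylic chloride. In one operation its lithium alkoxide/ester enolate dianion closes the five-membered ring by SN2′ attack, sets C-1′ and C-5′ relative to C-2′, and unmasks the isopropenyl group. The ester carbon then becomes the CH2 link to an isobutyryl methylphloroglucinol, which is finally dearomatised by prenylation at its methyl-bearing carbon.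

Key step: step 6

Remark on configuration: the target is (6R,1′S,2′R,5′R). C-2′ has the spatial arrangement of C-3 in (R)-linalool and no step touches it. The descriptor of the neighbouring methine reads S in ester, aldehyde and target and R in diol 12, through CIP ranking only.
Assumption: commercial (R)-(−)-linalool is used at the highest enantiopurity on offer; material from residual (S)-antipode should end after step 11 mainly as a diastereomer and be removed there.
Assumption: the sense of induction of the ligand in step 11 cannot be predicted safely; the two antipodes are equally available, and the route is written for the one that favours 20.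
Design remark on 9: the carbinol stays free because it is the chelating element. Chloride is preferred to bromide or sulfonate because it tolerates the amide base and slows direct displacement. Inverse addition, high dilution and a cold acid quench guard against retro-aldol cleavage and closure through oxygen.

Step 1
Reactants: 1 (R)-(−)-linalool
Product: 3 (3R)-3,7-dimethyloct-6-ene-1,3-diol, via B-alkyl-9-BBN adduct 2 (not isolated)
Conditions: 9-BBN (1.5 equiv), THF, 0 °C → rt; then 3 M NaOH, 30% H2O2, 0 °C → rt
Reagents that add atoms: hydrogen peroxide, OO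
Why: Brown hydroboration–oxidation; 9-BBN adds anti-Markovnikov to the monosubstituted vinyl group far faster than to the trisubstituted alkene, and the carbinol centre is not involved.

Step 2
Reactants: 3 (3R)-3,7-dimethyloct-6-ene-1,3-diol
Product: 5 (3R)-3-hydroxy-3,7-dimethyloct-6-enoic acid, via hydroxy aldehyde 4 (not isolated)
Conditions: TEMPO (0.2 equiv), PhI(OAc)2 (2.5 equiv), MeCN–H2O (1:1), rt
Reagents that add atoms: water, O
Why: Oxoammonium (TEMPO/BAIB) oxidation of the primary alcohol through the aldehyde hydrate to the acid; the tertiary alcohol cannot be oxidised and the trisubstituted alkene tolerates this chlorine-free oxidant.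

Step 3
Reactants: 5 (3R)-3-hydroxy-3,7-dimethyloct-6-enoic acid
Product: 6 methyl (3R)-3-hydroxy-3,7-dimethyloct-6-enoate
Conditions: MeI, K2CO3, DMF, rt
Reagents that add atoms: iodomethane, CI
Why: SN2 O-alkylation of the carboxylate; the weak base neither methylates the tertiary alcohol nor triggers retro-aldol cleavage.

Step 4
Reactants: 6 methyl (3R)-3-hydroxy-3,7-dimethyloct-6-enoate
Product: 8 methyl (3R,6E)-3,8-dihydroxy-3,7-dimethyloct-6-enoate, via enal 7 (not isolated)
Conditions: SeO2 (0.3 equiv), t-BuOOH (3 equiv), salicylic acid (0.1 equiv), CH2Cl2, 0 °C → rt; then NaBH4, MeOH, 0 °C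
Reagents that add atoms: tert-butyl hydroperoxide, CC(C)(C)OO (oxygen relayed through SeO2, O=[Se]=O)
Why: Riley allylic oxidation (ene reaction, then [2,3]-sigmatropic shift) attacks the (E)-methyl of a gem-dimethyl trisubstituted alkene, and the brief borohydride treatment returns over-oxidised enal to the same (E)-allylic alcohol.

Step 5
Reactants: 8 methyl (3R,6E)-3,8-dihydroxy-3,7-dimethyloct-6-enoate
Product: 9 methyl (3R,6E)-8-chloro-3-hydroxy-3,7-dimethyloct-6-enoate
Conditions: NCS, Me2S, CH2Cl2, −30 → 0 °C
Reagents that add atoms: N-chlorosuccinimide, O=C1CCC(=O)N1Cl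
Why: Corey–Kim-type chlorination; the primary allylic alkoxysulfonium salt is displaced by chloride without allylic transposition or E/Z loss, while the tertiary alcohol gives no displaceable species.

Step 6
Reactants: 9 methyl (3R,6E)-8-chloro-3-hydroxy-3,7-dimethyloct-6-enoate
Product: 11 methyl (1S,2R,5R)-2-hydroxy-2-methyl-5-(prop-1-en-2-yl)cyclopentane-1-carboxylate, via dilithio dianion 10 (not isolated)
Conditions: LDA (2.2 equiv), THF–DMPU (10:1), 0.02 M, 9 added slowly at −78 °C, then → −30 °C; AcOH, −78 °C
Reagents that add atoms: none
Why: Proposed new method: two equivalents of LDA convert 9 into the lithium alkoxide/ester enolate 10, held as a six-membered O–Li–O chelate, whose α-carbon adds to the CH= carbon (C-6) of the tethered allylic chloride while chloride departs from C-8 (intramolecular SN2′), so the C-1/C-5 ring bond and the isopropenyl group arise together. The closest known reaction types are the Fráter–Seebach alkylation of β-hydroxy ester dianions and the intramolecular ester-enolate SN2′ alkylation that gives 2-alkenylcyclopentanecarboxylates, and only their union on a tertiary aldol is new. The cyclopentane closes in the 5-exo-trig mode. C-1 is set by the chelate, because the carbinol C–O bond lies near the enolate plane, the pseudo-axial tether is the only carbinol substituent able to reach the π-face, and the ester therefore ends cis to the hydroxyl; C-5 is set by the developing isopropenyl group taking the pseudo-equatorial site beside the enolate C–H and away from C(OMe)OLi, i.e. trans to the ester. The step needs C- over O-alkylation (the dianion carbon is far more nucleophilic than the chelated tertiary alkoxide, whose own 5-exo SN2′ path to a tetrahydrofuran is the competitor), SN2′ over SN2 (five- against seven-membered ring) and no retro-aldol cleavage (lithium counter-ion, low temperature, cold acid quench).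

Step 7
Reactants: 11 methyl (1S,2R,5R)-2-hydroxy-2-methyl-5-(prop-1-en-2-yl)cyclopentane-1-carboxylate
Product: 12 (1R,2R,3R)-2-(hydroxymethyl)-1-methyl-3-(prop-1-en-2-yl)cyclopentan-1-ol
Conditions: LiAlH4, Et2O, 0 °C
Reagents that add atoms: none
Why: Hydride reduction of the ester to the primary alcohol is faster than any cleavage of the aluminium alkoxide and leaves the isolated alkene and all three stereocentres untouched.

Step 8
Reactants: 12 (1R,2R,3R)-2-(hydroxymethyl)-1-methyl-3-(prop-1-en-2-yl)cyclopentan-1-ol
Product: 13 (1S,2R,5R)-2-hydroxy-2-methyl-5-(prop-1-en-2-yl)cyclopentane-1-carbaldehyde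
Conditions: TEMPO (0.1 equiv), PhI(OAc)2 (1.1 equiv), CH2Cl2, rt; used without storage
Reagents that add atoms: none
Why: Anhydrous oxoammonium oxidation stops at the aldehyde under base-free conditions, and the formyl group already sits trans to both flanking carbon substituents, so epimerisation at C-1 has no driving force.

Step 9
Reactants: 14 2-methylphloroglucinol; 15 isobutyryl chloride
Product: 16 1-(2,4,6-trihydroxy-3-methylphenyl)-2-methylpropan-1-one
Conditions: AlCl3 (4 equiv), PhNO2–CH2Cl2, rt → 50 °C; 1 M HCl
Reagents that add atoms: none
Why: Friedel–Crafts acylation; the two free ring positions of 14 are equivalent, so one regioisomer results, and the chelated ketone deactivates the ring towards a second acylation.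

Step 10
Reactants: 13 (1S,2R,5R)-2-hydroxy-2-methyl-5-(prop-1-en-2-yl)cyclopentane-1-carbaldehyde; 16 1-(2,4,6-trihydroxy-3-methylphenyl)-2-methylpropan-1-one
Product: 18 1-[2,4,6-trihydroxy-3-{[(1S,2R,5R)-2-hydroxy-2-methyl-5-(prop-1-en-2-yl)cyclopentyl]methyl}-5-methylphenyl]-2-methylpropan-1-one, via ortho-quinone methide 17 (not isolated)
Conditions: 16 (1.3 equiv), Hantzsch ester (1.5 equiv), L-proline (0.2 equiv), MeCN, rt; 13 added last
Reagents that add atoms: none
Why: Knoevenagel condensation/transfer hydrogenation cascade (three-component reductive alkylation); the only free ring carbon of 16 condenses with 13 to the quinone methide 17, which excess Hantzsch ester should reduce by conjugate hydride transfer before it can tautomerise or fragment, and C-1′ keeps its thermodynamically preferred configuration.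

Step 11
Reactants: 18 1-[2,4,6-trihydroxy-3-{[(1S,2R,5R)-2-hydroxy-2-methyl-5-(prop-1-en-2-yl)cyclopentyl]methyl}-5-methylphenyl]-2-methylpropan-1-one; 19 prenyl acetate
Product: 20 (6R)-3,5-dihydroxy-4-{[(1S,2R,5R)-2-hydroxy-2-methyl-5-(prop-1-en-2-yl)cyclopentyl]methyl}-6-methyl-6-(3-methylbut-2-en-1-yl)-2-(2-methylpropanoyl)cyclohexa-2,4-dien-1-one (target)
Conditions: Pd2(dba)3·CHCl3 (2.5 mol %), DACH-phenyl Trost ligand (7.5 mol %) of the handedness required for 20, 19 (1.05 equiv), Et3N (1.1 equiv), degassed CH2Cl2, 0 °C → rt
Reagents that add atoms: none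
Why: Proposed new method: Pd(0) ionises 19 to the 1,1-dimethylallyl complex inside the chiral pocket of the ligand and the ammonium phenolate of 18 attacks its CH2 terminus through the methyl-bearing ring carbon (the carbon bearing the cyclopentylmethyl arm is more shielded, attack at the CMe2 terminus would create vicinal quaternary carbons, and O-prenyl ethers re-ionise and are funnelled to the C-alkylated vinylogous acid), so C-6 is set by the catalyst because the cyclopentane stereocentres are too remote to bias either face; the closest known reaction types are the Pd-catalysed asymmetric allylic dearomatisation of naphthols with this ligand family, the racemic Pd(0)-catalysed dearomative allylation of acylphloroglucinols and the base-mediated dearomative prenylation of 3-alkyl-5-methyl acylphloroglucinols at the C-methyl carbon.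

Compound list
1 | (R)-(−)-linalool | CC(C)=CCC[C@@](C)(O)C=C | starting material
2 | 9-[(3S)-3-hydroxy-3,7-dimethyloct-6-en-1-yl]-9-borabicyclo[3.3.1]nonane (same spatial arrangement as 1; descriptor changes by ranking only) | CC(C)=CCC[C@@](C)(O)CCB1C2CCCC1CCC2 | intermediate
3 | (3R)-3,7-dimethyloct-6-ene-1,3-diol | CC(C)=CCC[C@@](C)(O)CCO | intermediate
4 | (3R)-3-hydroxy-3,7-dimethyloct-6-enal | CC(C)=CCC[C@@](C)(O)CC=O | intermediate
5 | (3R)-3-hydroxy-3,7-dimethyloct-6-enoic acid | CC(C)=CCC[C@@](C)(O)CC(=O)O | intermediate
6 | methyl (3R)-3-hydroxy-3,7-dimethyloct-6-enoate | CC(C)=CCC[C@@](C)(O)CC(=O)OC | intermediate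
7 | methyl (3R,6E)-3-hydroxy-3,7-dimethyl-8-oxooct-6-enoate | O=C/C(C)=C/CC[C@@](C)(O)CC(=O)OC | intermediate
8 | methyl (3R,6E)-3,8-dihydroxy-3,7-dimethyloct-6-enoate | OC/C(C)=C/CC[C@@](C)(O)CC(=O)OC | intermediate
9 | methyl (3R,6E)-8-chloro-3-hydroxy-3,7-dimethyloct-6-enoate | ClC/C(C)=C/CC[C@@](C)(O)CC(=O)OC | intermediate
10 | dilithium alkoxide/enolate of 9 (enolate O–Li cis to the carbinol carbon, chelated) | ClC/C(C)=C/CC[C@@](C)(O[Li])/C=C(\O[Li])OC | intermediate
11 | methyl (1S,2R,5R)-2-hydroxy-2-methyl-5-(prop-1-en-2-yl)cyclopentane-1-carboxylate (ester cis to OH, trans to isopropenyl) | C=C(C)[C@@H]1CC[C@@](C)(O)[C@H]1C(=O)OC | intermediate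
12 | (1R,2R,3R)-2-(hydroxymethyl)-1-methyl-3-(prop-1-en-2-yl)cyclopentan-1-ol | C=C(C)[C@@H]1CC[C@@](C)(O)[C@H]1CO | intermediate
13 | (1S,2R,5R)-2-hydroxy-2-methyl-5-(prop-1-en-2-yl)cyclopentane-1-carbaldehyde | C=C(C)[C@@H]1CC[C@@](C)(O)[C@H]1C=O | intermediate
14 | 2-methylphloroglucinol | Cc1c(O)cc(O)cc1O | starting material
15 | isobutyryl chloride | CC(C)C(=O)Cl | starting material
16 | 1-(2,4,6-trihydroxy-3-methylphenyl)-2-methylpropan-1-one | CC(C)C(=O)c1c(O)cc(O)c(C)c1O | intermediate
17 | ortho-quinone methide from 13 and 16 (exocyclic alkene geometry open) | C=C(C)[C@@H]1CC[C@@](C)(O)[C@H]1C=C1C(=O)C(C)=C(O)C(C(=O)C(C)C)=C1O | intermediate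
18 | 1-[2,4,6-trihydroxy-3-{[(1S,2R,5R)-2-hydroxy-2-methyl-5-(prop-1-en-2-yl)cyclopentyl]methyl}-5-methylphenyl]-2-methylpropan-1-one | C=C(C)[C@@H]1CC[C@@](C)(O)[C@H]1Cc1c(O)c(C)c(O)c(C(=O)C(C)C)c1O | intermediate
19 | prenyl acetate (3-methylbut-2-en-1-yl acetate) | CC(C)=CCOC(C)=O | starting material
20 | (6R)-3,5-dihydroxy-4-{[(1S,2R,5R)-2-hydroxy-2-methyl-5-(prop-1-en-2-yl)cyclopentyl]methyl}-6-methyl-6-(3-methylbut-2-en-1-yl)-2-(2-methylpropanoyl)cyclohexa-2,4-dien-1-one | C=C(C)[C@@H]1CC[C@@](C)(O)[C@H]1CC1=C(O)[C@@](C)(CC=C(C)C)C(=O)C(C(=O)C(C)C)=C1O | target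

Total step count: 11. Longest linear sequence: 10 (steps 1–8, 10, 11).

Steps most likely to fail

Step 6. Several processes could compete with ring closure:
- retro-aldol cleavage of the tertiary aldolate on warming;
- closure through the alkoxide oxygen;
- base-induced loss of HCl from the allylic chloride;
- weak trans selectivity at C-5.

The fallback sets out from 8 and returns at 11. It replaces the hard dianion by a neutral nucleophile and a π-allylpalladium electrophile. Both belong to known chemistry: the Pd(0)-catalysed allylation of ketene silyl acetals with allylic carbonates, and Tsuji–Trost 5-exo closures to 2-alkenylcyclopentanecarboxylates.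

The primary allylic hydroxyl of 8 is acylated (ClCO2Me, pyridine, CH2Cl2, 0 °C) to methyl (3R,6E)-3-hydroxy-8-(methoxycarbonyloxy)-3,7-dimethyloct-6-enoate F1. LDA (2.2 equiv) with TMSCl present (THF, −78 °C → rt) gives the ketene methyl trimethylsilyl acetal bearing the carbinol as its trimethylsilyl ether F2, so no free alkoxide survives. Pd2(dba)3/dppe in THF at reflux ionises the carbonate. The liberated methoxide unmasks the enolate next to the allyl complex, and five-ring closure should give methyl (1S,2R,5R)-2-methyl-5-(prop-1-en-2-yl)-2-(trimethylsilyloxy)cyclopentane-1-carboxylate F3. In F3 the ester is trans to both flanking carbon groups, which is also the thermodynamic arrangement. Citric acid in methanol frees 11.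

Step 11. The risks are poor facial selectivity at the remote prochiral carbon, alkylation at the other substituted ring carbon, and a second prenylation.

The fallback sets out from 18 and returns at 20, and gives up reagent control in favour of separation. Compound 18 is prenylated under the conditions established for 3-alkyl-5-methyl acylphloroglucinols (prenyl bromide, aqueous KOH, 0 °C), which deliver C-alkylation at the methyl-bearing carbon. Both configurations at C-6 are expected. Because the cyclopentane is enantiopure they are diastereomers: the target 20 and the (6S)-epimer of the target F4. The two are parted by preparative HPLC.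

Step 10. The risks fall on two species:
- the hydroxy aldehyde may dehydrate or undergo retro-aldol opening under amine catalysis;
- the quinone methide may be diverted by tautomerisation, by aromatisation-driven fragmentation of the β-hydroxy unit, or by capture with a second arene.

The fallback sets out from 12 and returns at 18. It avoids both aldehyde and quinone methide by switching to direct C-alkylation, as known for acylphloroglucinol anions and β-branched primary iodides.

Iodination of the primary alcohol (I2, PPh3, imidazole, CH2Cl2, 0 °C) gives (1R,2S,3R)-2-(iodomethyl)-1-methyl-3-(prop-1-en-2-yl)cyclopentan-1-ol F5. TESOTf/2,6-lutidine masks the carbinol, and so blocks oxetane formation, as triethyl{[(1R,2S,3R)-2-(iodomethyl)-1-methyl-3-(prop-1-en-2-yl)cyclopentyl]oxy}silane F6. The lithium phenolate of 16 (LiHMDS, THF–DMPU, 0 → 50 °C), whose tight ion pairing favours carbon over oxygen, is alkylated at its free ring carbon to the triethylsilyl ether of 18 F7. HF·pyridine in THF then releases 18. Modest efficiency is to be expected for this displacement.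

Further compounds
F1 | step 6 | methyl (3R,6E)-3-hydroxy-8-(methoxycarbonyloxy)-3,7-dimethyloct-6-enoate | COC(=O)OC/C(C)=C/CC[C@@](C)(O)CC(=O)OC
F2 | step 6 | ketene methyl trimethylsilyl acetal of F1 with the (3R)-carbinol as trimethylsilyl ether | COC(=O)OC/C(C)=C/CC[C@@](C)(O[Si](C)(C)C)C=C(OC)O[Si](C)(C)C
F3 | step 6 | methyl (1S,2R,5R)-2-methyl-5-(prop-1-en-2-yl)-2-(trimethylsilyloxy)cyclopentane-1-carboxylate | C=C(C)[C@@H]1CC[C@@](C)(O[Si](C)(C)C)[C@H]1C(=O)OC
F4 | step 11 | (6S)-epimer of the target | C=C(C)[C@@H]1CC[C@@](C)(O)[C@H]1CC1=C(O)[C@](C)(CC=C(C)C)C(=O)C(C(=O)C(C)C)=C1O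
F5 | step 10 | (1R,2S,3R)-2-(iodomethyl)-1-methyl-3-(prop-1-en-2-yl)cyclopentan-1-ol | C=C(C)[C@@H]1CC[C@@](C)(O)[C@H]1CI
F6 | step 10 | triethyl{[(1R,2S,3R)-2-(iodomethyl)-1-methyl-3-(prop-1-en-2-yl)cyclopentyl]oxy}silane | C=C(C)[C@@H]1CC[C@@](C)(O[Si](CC)(CC)CC)[C@H]1CI
F7 | step 10 | 1-[2,4,6-trihydroxy-3-methyl-5-({(1S,2R,5R)-2-methyl-5-(prop-1-en-2-yl)-2-[(triethylsilyl)oxy]cyclopentyl}methyl)phenyl]-2-methylpropan-1-one | C=C(C)[C@@H]1CC[C@@](C)(O[Si](CC)(CC)CC)[C@H]1Cc1c(O)c(C)c(O)c(C(=O)C(C)C)c1O
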